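**Plan**

Cuts: C1–H and C1–C8a come first (ring B: iminium reduction, Bischler–Napieralski closure). Ring A is then cut at C4a–C8a, C8–C8a, C6–C7 and C5–C6, and last the C4a=C5 alkene of the open-chain precursor (olefination).
Enabling feature: ring A is a resorcinol diether (O on C6 and C8, H on C7) with the naphthyl on C5 beside the C4a side chain. C6–C8a–C4a–C5 map onto a vinylketene and C7–C8 onto an alkynyl ether.
Forward order: naphthalene (aryne acyl-alkylation/aldol, formylation), olefination with the alaninol-derived phosphonate, α-diazo enone, ring A, ring B.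
Stereochemistry: C3 (S) is carried unchanged from Boc-L-alaninol. C1 (R) comes from hydride attack on the cyclic iminium ion anti to the C3 methyl group (1,3-cis).
Safeguards: nitrogen carries Boc and methyl before any ketene exists, the diazo group comes from diazo transfer onto a methyl enone, and methoxyacetylene brings the C8 oxygen in as OMe.

Key step: step 13

Assumption: the drawn structure fixes C1 and C3 but not the hindered C5–C1' biaryl axis, so both atropo-diastereomers of the (1R,3S) compound are taken to fit it; they should form without control in step 13, are carried together, and are parted by chromatography after step 16.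

**Route**

Step 1
Reactants: 1 3-methoxy-2-(trimethylsilyl)phenyl trifluoromethanesulfonate; 2 acetylacetone
Product: 5 8-methoxy-3-methylnaphthalen-1-ol, via 3-methoxybenzyne 3 (not isolated), via aryl diketone 4 (not isolated)
Conditions: CsF, MeCN, 80 °C; then NaOMe, MeOH, 60 °C; aq HCl work-up
Reagents that add atoms: none
Why: Fluoride unmasks aryne 3, the acetylacetone enolate adds at the aryne carbon meta to OMe and the resulting ortho aryl anion attacks a ketone so that fragmentation inserts the aryne into the C–C bond (aryne acyl-alkylation) with the acetyl group next to OMe, and methoxide then closes 4 by intramolecular aldol condensation of the acetyl CH3 onto the more electrophilic aliphatic ketone, with aromatisation making it irreversible.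

Step 2
Reactants: 5 8-methoxy-3-methylnaphthalen-1-ol
Product: 6 8-methoxy-3-methylnaphthalen-1-yl acetate
Conditions: Ac2O, pyridine, DMAP (cat.), CH2Cl2, rt
Reagents that add atoms: acetic anhydride CC(=O)OC(C)=O
Why: DMAP-catalysed O-acylation, which makes the methyl-bearing ring the less electron-rich of the two for the next step.

Step 3
Reactants: 6 8-methoxy-3-methylnaphthalen-1-yl acetate
Product: 8 5-formyl-8-methoxy-3-methylnaphthalen-1-yl acetate, via aryl iminium chloride 7 (not isolated)
Conditions: POCl3, DMF, 0 → 80 °C; then H2O, rt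
Reagents that add atoms: N,N-dimethylformamide CN(C)C=O; water O
Why: Vilsmeier–Haack formylation, a weak and selective electrophile that should attack the α-position para to the only strong donor left (the C8 methoxy group), because the acetoxy ring is deactivated and its free α-position is flanked by the methyl group.

Step 4
Reactants: 8 5-formyl-8-methoxy-3-methylnaphthalen-1-yl acetate
Product: 10 4,5-dimethoxy-7-methylnaphthalene-1-carbaldehyde, via free naphthol 9 (not isolated)
Conditions: K2CO3, MeOH, rt; then MeI, DMF, rt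
Reagents that add atoms: iodomethane CI
Why: Methanolysis of the aryl acetate followed in the same flask by Williamson O-methylation of the naphthoxide, conditions that leave the non-enolisable aldehyde untouched.

Step 5
Reactants: 11 Boc-L-alaninol, tert-butyl N-[(2S)-1-hydroxypropan-2-yl]carbamate
Product: 12 tert-butyl (4S)-4-methyl-1,2,3-oxathiazolidine-3-carboxylate 2-oxide (both sulfur epimers)
Conditions: SOCl2, pyridine, MeCN, −40 °C → rt
Reagents that add atoms: thionyl chloride O=S(Cl)Cl
Why: Cyclic sulfamidite formation, in which SOCl2 bridges the carbamate N–H and the primary O–H while pyridine takes up the acid and the C–N stereocentre is not touched.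

Step 6
Reactants: 12 tert-butyl (4S)-4-methyl-1,2,3-oxathiazolidine-3-carboxylate 2-oxide
Product: 13 tert-butyl (4S)-4-methyl-1,2,3-oxathiazolidine-3-carboxylate 2,2-dioxide
Conditions: RuCl3·xH2O (cat.), NaIO4, MeCN/H2O, 0 °C
Reagents that add atoms: sodium periodate [Na+].[O-]I(=O)(=O)=O
Why: Ruthenium-catalysed periodate oxidation of the sulfamidite sulfur to the cyclic sulfamidate, the standard way to turn a 1,2-amino alcohol into a clean primary electrophile.

Step 7
Reactants: 13 tert-butyl (4S)-4-methyl-1,2,3-oxathiazolidine-3-carboxylate 2,2-dioxide; 14 diethyl (N-methoxy-N-methylcarbamoylmethyl)phosphonate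
Product: 16 diethyl [(4S)-4-(tert-butoxycarbonylamino)-1-[methoxy(methyl)amino]-1-oxopentan-2-yl]phosphonate (both C2 epimers), via sodium N-sulfamate 15 (not isolated)
Conditions: NaH, THF/DMF, 0 → 50 °C; then 10% aq citric acid, rt
Reagents that add atoms: none
Why: SN2 opening of the cyclic sulfamidate at its primary oxygen-bearing carbon by the phosphonate-stabilised carbanion, after which mild acid hydrolyses only the N–SO3 bond of 15, the (S) centre staying a spectator and the new centre next to phosphorus being erased in step 8.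

Step 8
Reactants: 16 diethyl [(4S)-4-(tert-butoxycarbonylamino)-1-[methoxy(methyl)amino]-1-oxopentan-2-yl]phosphonate; 10 4,5-dimethoxy-7-methylnaphthalene-1-carbaldehyde
Product: 17 (E)-2-[(2S)-2-(tert-butoxycarbonylamino)propyl]-3-(4,5-dimethoxy-7-methylnaphthalen-1-yl)-N-methoxy-N-methylprop-2-enamide
Conditions: NaH, THF, 0 °C; then 10, 0 → 65 °C; chromatography
Reagents that add atoms: none
Why: Horner–Wadsworth–Emmons olefination, in which reversible addition and the preference for the aryl group trans to the carboxamide should favour the E alkene, the minor Z isomer being removed by chromatography.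

Step 9
Reactants: 17 (E)-2-[(2S)-2-(tert-butoxycarbonylamino)propyl]-3-(4,5-dimethoxy-7-methylnaphthalen-1-yl)-N-methoxy-N-methylprop-2-enamide
Product: 18 (E)-2-[(2S)-2-[tert-butoxycarbonyl(methyl)amino]propyl]-3-(4,5-dimethoxy-7-methylnaphthalen-1-yl)-N-methoxy-N-methylprop-2-enamide
Conditions: NaH, MeI, DMF, 0 °C
Reagents that add atoms: iodomethane CI
Why: N-Alkylation of the carbamate anion (no competing acidic C–H is present), which installs the N-methyl group of the target and removes the only N–H, a group that could otherwise add to the ketene of step 13 through a six-membered ring.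

Step 10
Reactants: 18 (E)-2-[(2S)-2-[tert-butoxycarbonyl(methyl)amino]propyl]-3-(4,5-dimethoxy-7-methylnaphthalen-1-yl)-N-methoxy-N-methylprop-2-enamide
Product: 19 tert-butyl N-[(2S,4E)-4-acetyl-5-(4,5-dimethoxy-7-methylnaphthalen-1-yl)pent-4-en-2-yl]-N-methylcarbamate
Conditions: MeMgBr, THF, −20 → 0 °C; aq work-up
Reagents that add atoms: methylmagnesium bromide C[Mg]Br
Why: Weinreb ketone synthesis, in which the N-methoxy-N-methylamide takes up one methyl nucleophile at the carbonyl carbon and releases the ketone only on work-up, so neither over-addition nor conjugate addition is expected.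

Step 11
Reactants: 19 tert-butyl N-[(2S,4E)-4-acetyl-5-(4,5-dimethoxy-7-methylnaphthalen-1-yl)pent-4-en-2-yl]-N-methylcarbamate
Product: 21 tert-butyl N-[(2S,4E)-4-(2-diazoacetyl)-5-(4,5-dimethoxy-7-methylnaphthalen-1-yl)pent-4-en-2-yl]-N-methylcarbamate, via trifluoroacetyl ketone 20 (not isolated)
Conditions: LiN(SiMe3)2, THF, −78 °C; CF3CO2CH2CF3; aq HCl wash; then 4-AcNHC6H4SO2N3, Et3N, H2O, MeCN, rt
Reagents that add atoms: 4-acetamidobenzenesulfonyl azide CC(=O)Nc1ccc(cc1)S(=O)(=O)N=[N+]=[N-]; 2,2,2-trifluoroethyl trifluoroacetate FC(F)(F)COC(=O)C(F)(F)F (its CF3CO group stays only in 20)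
Why: Detrifluoroacetylative diazo transfer (a deacylative Regitz-type transfer), in which kinetic deprotonation can occur only at the acetyl CH3, Claisen acylation activates that carbon and the sulfonyl azide delivers N2 with loss of the trifluoroacetyl group, so that no diazomethane, which adds to conjugated double bonds as a 1,3-dipole, ever meets the enone.

Step 12
Reactants: 22 chloroacetaldehyde dimethyl acetal
Product: 24 methoxyacetylene, via sodium methoxyacetylide 23 (not isolated)
Conditions: NaNH2 (3 equiv), liquid NH3, −33 °C; evaporate NH3; cold saturated aq NaCl; distil into cold ClCH2CH2Cl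
Reagents that add atoms: none
Why: Twofold base-induced elimination (methanol, then HCl) from the α-chloro acetal, the classical route to alkoxyacetylenes, the third equivalent of base holding the product as acetylide 23 until the cold aqueous quench.

Step 13
Reactants: 21 tert-butyl N-[(2S,4E)-4-(2-diazoacetyl)-5-(4,5-dimethoxy-7-methylnaphthalen-1-yl)pent-4-en-2-yl]-N-methylcarbamate; 24 methoxyacetylene
Product: 29 tert-butyl N-[(2S)-1-[2-(4,5-dimethoxy-7-methylnaphthalen-1-yl)-3-hydroxy-5-methoxyphenyl]propan-2-yl]-N-methylcarbamate, via vinylketene 25 (not isolated), via alkenylcyclobutenone 26 (not isolated), via dienylketene 27 (not isolated), via cyclohexadienone 28 (not isolated)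
Conditions: 24 (excess), degassed ClCH2CH2Cl, hν (254 nm, quartz), rt, closed vessel; then 80 °C, dark
Reagents that add atoms: none
Why: Light expels N2 from 21 and the alkenyl group shifts from the carbonyl carbon to the diazo carbon (photochemical Wolff rearrangement, new C4a–C8a bond) to give vinylketene 25 with the E geometry kept. The ketene carbon (future C6) bonds to the unsubstituted, nucleophilic carbon of 24 (C7) and the ketene α-carbon (C8a) to the oxygen-bearing carbon (C8) in a polar (2+2) cycloaddition that closes the transient four-membered ring of 4-alkenyl-3-methoxycyclobutenone 26. Light or heat opens 26 by 4π electrocyclic cleavage of C6–C8a to dienylketene 27, ring A closes by 6π electrocyclisation (C5–C6) to dienone 28, and tautomerisation to phenol 29 makes the sequence irreversible. The closest known reaction type is the second-generation Danheiser benzannulation of α-diazo enones with alkoxy- and siloxyalkynes. No lasting stereocentre is created (the sp3 centres of 26 and 28 vanish and the C5–C1' axis forms without control), and C3 is a spectator. The step needs regioselectivity, secured by the polarisation of the ynol ether, and chemoselectivity for the alkyne, secured by the absence of any N–H or O–H in 21, by the excess of 24 and by the E alkene, which holds the naphthyl trans to the ketene so that the ketene cannot close onto naphthalene C2' and the naphthyl lies outside in the 6π transition state.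

Step 14
Reactants: 29 tert-butyl N-[(2S)-1-[2-(4,5-dimethoxy-7-methylnaphthalen-1-yl)-3-hydroxy-5-methoxyphenyl]propan-2-yl]-N-methylcarbamate
Product: 30 tert-butyl N-[(2S)-1-[2-(4,5-dimethoxy-7-methylnaphthalen-1-yl)-3,5-dimethoxyphenyl]propan-2-yl]-N-methylcarbamate
Conditions: MeI, K2CO3, DMF, rt → 40 °C
Reagents that add atoms: iodomethane CI
Why: Williamson ether synthesis on the only acidic O–H of the molecule, which completes the C6/C8 dimethoxy pattern.

Step 15
Reactants: 30 tert-butyl N-[(2S)-1-[2-(4,5-dimethoxy-7-methylnaphthalen-1-yl)-3,5-dimethoxyphenyl]propan-2-yl]-N-methylcarbamate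
Product: 32 N-[(2S)-1-[2-(4,5-dimethoxy-7-methylnaphthalen-1-yl)-3,5-dimethoxyphenyl]propan-2-yl]-N-methylacetamide, via amine hydrochloride 31 (not isolated)
Conditions: HCl (4 M in dioxane), rt; evaporate; Ac2O, Et3N, CH2Cl2, 0 °C → rt
Reagents that add atoms: acetic anhydride CC(=O)OC(C)=O
Why: Acidolysis of the Boc group (HCl in dioxane rather than CF3CO2H, to limit tert-butylation of the electron-rich rings) followed by N-acetylation of the liberated secondary amine in the same flask.

Step 16
Reactants: 32 N-[(2S)-1-[2-(4,5-dimethoxy-7-methylnaphthalen-1-yl)-3,5-dimethoxyphenyl]propan-2-yl]-N-methylacetamide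
Product: 34 (1R,3S)-5-(4,5-dimethoxy-7-methylnaphthalen-1-yl)-6,8-dimethoxy-1,2,3-trimethyl-1,2,3,4-tetrahydroisoquinoline, via dihydroisoquinolinium chloride 33 (not isolated)
Conditions: POCl3, MeCN, 80 °C; evaporate; NaBH4, MeOH, −20 → 0 °C; chromatographic separation of the two atropo-diastereomers
Reagents that add atoms: none
Why: Bischler–Napieralski cyclisation of the tertiary acetamide closes ring B at C8a, the only free position ortho to the side chain and one activated by the ortho C8 and para C6 methoxy groups, and NaBH4 then attacks iminium ion 33 at C1 from the face opposite the C3 methyl group, which allylic strain with the N-methyl group holds pseudo-axial, so that the 1,3-cis (1R,3S) amine is expected.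

**Compound list**

1 | 3-methoxy-2-(trimethylsilyl)phenyl trifluoromethanesulfonate | COc1cccc(OS(=O)(=O)C(F)(F)F)c1[Si](C)(C)C | starting material
2 | acetylacetone (pentane-2,4-dione) | CC(=O)CC(C)=O | starting material
3 | 3-methoxybenzyne | COC1=CC=CC#C1 | intermediate
4 | 1-(2-acetyl-3-methoxyphenyl)propan-2-one | COc1cccc(CC(C)=O)c1C(C)=O | intermediate
5 | 8-methoxy-3-methylnaphthalen-1-ol | COc1cccc2cc(C)cc(O)c12 | intermediate
6 | 8-methoxy-3-methylnaphthalen-1-yl acetate | COc1cccc2cc(C)cc(OC(C)=O)c12 | intermediate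
7 | [(5-acetoxy-4-methoxy-7-methylnaphthalen-1-yl)methylidene]dimethylammonium chloride | COc1ccc(C=[N+](C)C)c2cc(C)cc(OC(C)=O)c12.[Cl-] | intermediate
8 | 5-formyl-8-methoxy-3-methylnaphthalen-1-yl acetate | COc1ccc(C=O)c2cc(C)cc(OC(C)=O)c12 | intermediate
9 | 5-hydroxy-4-methoxy-7-methylnaphthalene-1-carbaldehyde | COc1ccc(C=O)c2cc(C)cc(O)c12 | intermediate
10 | 4,5-dimethoxy-7-methylnaphthalene-1-carbaldehyde | COc1ccc(C=O)c2cc(C)cc(OC)c12 | intermediate
11 | Boc-L-alaninol, tert-butyl N-[(2S)-1-hydroxypropan-2-yl]carbamate | C[C@H](NC(=O)OC(C)(C)C)CO | starting material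
12 | tert-butyl (4S)-4-methyl-1,2,3-oxathiazolidine-3-carboxylate 2-oxide (both sulfur epimers) | C[C@H]1COS(=O)N1C(=O)OC(C)(C)C | intermediate
13 | tert-butyl (4S)-4-methyl-1,2,3-oxathiazolidine-3-carboxylate 2,2-dioxide | C[C@H]1COS(=O)(=O)N1C(=O)OC(C)(C)C | intermediate
14 | diethyl (N-methoxy-N-methylcarbamoylmethyl)phosphonate | CCOP(=O)(CC(=O)N(C)OC)OCC | starting material
15 | sodium N-(tert-butoxycarbonyl)-N-[(2S)-4-(diethoxyphosphoryl)-5-[methoxy(methyl)amino]-5-oxopentan-2-yl]sulfamate | CCOP(=O)(OCC)C(C[C@H](C)N(C(=O)OC(C)(C)C)S(=O)(=O)[O-])C(=O)N(C)OC.[Na+] | intermediate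
16 | diethyl [(4S)-4-(tert-butoxycarbonylamino)-1-[methoxy(methyl)amino]-1-oxopentan-2-yl]phosphonate (both C2 epimers) | CCOP(=O)(OCC)C(C[C@H](C)NC(=O)OC(C)(C)C)C(=O)N(C)OC | intermediate
17 | (E)-2-[(2S)-2-(tert-butoxycarbonylamino)propyl]-3-(4,5-dimethoxy-7-methylnaphthalen-1-yl)-N-methoxy-N-methylprop-2-enamide | CON(C)C(=O)/C(C[C@H](C)NC(=O)OC(C)(C)C)=C/c1ccc(OC)c2c(OC)cc(C)cc12 | intermediate
18 | (E)-2-[(2S)-2-[tert-butoxycarbonyl(methyl)amino]propyl]-3-(4,5-dimethoxy-7-methylnaphthalen-1-yl)-N-methoxy-N-methylprop-2-enamide | CON(C)C(=O)/C(C[C@H](C)N(C)C(=O)OC(C)(C)C)=C/c1ccc(OC)c2c(OC)cc(C)cc12 | intermediate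
19 | tert-butyl N-[(2S,4E)-4-acetyl-5-(4,5-dimethoxy-7-methylnaphthalen-1-yl)pent-4-en-2-yl]-N-methylcarbamate | CC(=O)/C(C[C@H](C)N(C)C(=O)OC(C)(C)C)=C/c1ccc(OC)c2c(OC)cc(C)cc12 | intermediate
20 | tert-butyl N-[(2S,4E)-5-(4,5-dimethoxy-7-methylnaphthalen-1-yl)-4-(4,4,4-trifluoro-3-oxobutanoyl)pent-4-en-2-yl]-N-methylcarbamate | FC(F)(F)C(=O)CC(=O)/C(C[C@H](C)N(C)C(=O)OC(C)(C)C)=C/c1ccc(OC)c2c(OC)cc(C)cc12 | intermediate
21 | tert-butyl N-[(2S,4E)-4-(2-diazoacetyl)-5-(4,5-dimethoxy-7-methylnaphthalen-1-yl)pent-4-en-2-yl]-N-methylcarbamate | [N-]=[N+]=CC(=O)/C(C[C@H](C)N(C)C(=O)OC(C)(C)C)=C/c1ccc(OC)c2c(OC)cc(C)cc12 | intermediate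
22 | chloroacetaldehyde dimethyl acetal (2-chloro-1,1-dimethoxyethane) | COC(CCl)OC | starting material
23 | sodium methoxyacetylide | COC#[C-].[Na+] | intermediate
24 | methoxyacetylene | COC#C | intermediate
25 | vinylketene, tert-butyl N-[(2S,4E)-5-(4,5-dimethoxy-7-methylnaphthalen-1-yl)-4-(2-oxoethenyl)pent-4-en-2-yl]-N-methylcarbamate | O=C=C/C(C[C@H](C)N(C)C(=O)OC(C)(C)C)=C/c1ccc(OC)c2c(OC)cc(C)cc12 | intermediate
26 | 4-alkenyl-3-methoxycyclobut-2-en-1-one, tert-butyl N-[(2S,4E)-5-(4,5-dimethoxy-7-methylnaphthalen-1-yl)-4-(2-methoxy-4-oxocyclobut-2-en-1-yl)pent-4-en-2-yl]-N-methylcarbamate (both ring epimers) | O=C1C=C(OC)C1/C(C[C@H](C)N(C)C(=O)OC(C)(C)C)=C/c1ccc(OC)c2c(OC)cc(C)cc12 | intermediate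
27 | dienylketene O=C=CH–C(OMe)=CH–C(side chain)=CH–naphthyl, ketenyl and dienyl ends cis on the central alkene | O=C=C/C(OC)=C\C(C[C@H](C)N(C)C(=O)OC(C)(C)C)=C\c1ccc(OC)c2c(OC)cc(C)cc12 | intermediate
28 | 6-naphthyl-3-methoxy-5-(side chain)cyclohexa-2,4-dien-1-one (keto tautomer of 29, both C6 epimers) | O=C1C=C(OC)C=C(C[C@H](C)N(C)C(=O)OC(C)(C)C)C1c1ccc(OC)c2c(OC)cc(C)cc12 | intermediate
29 | tert-butyl N-[(2S)-1-[2-(4,5-dimethoxy-7-methylnaphthalen-1-yl)-3-hydroxy-5-methoxyphenyl]propan-2-yl]-N-methylcarbamate | Oc1cc(OC)cc(C[C@H](C)N(C)C(=O)OC(C)(C)C)c1-c1ccc(OC)c2c(OC)cc(C)cc12 | intermediate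
30 | tert-butyl N-[(2S)-1-[2-(4,5-dimethoxy-7-methylnaphthalen-1-yl)-3,5-dimethoxyphenyl]propan-2-yl]-N-methylcarbamate | COc1cc(OC)cc(C[C@H](C)N(C)C(=O)OC(C)(C)C)c1-c1ccc(OC)c2c(OC)cc(C)cc12 | intermediate
31 | (2S)-1-[2-(4,5-dimethoxy-7-methylnaphthalen-1-yl)-3,5-dimethoxyphenyl]-N-methylpropan-2-amine hydrochloride | COc1cc(OC)cc(C[C@H](C)NC)c1-c1ccc(OC)c2c(OC)cc(C)cc12.Cl | intermediate
32 | N-[(2S)-1-[2-(4,5-dimethoxy-7-methylnaphthalen-1-yl)-3,5-dimethoxyphenyl]propan-2-yl]-N-methylacetamide | COc1cc(OC)cc(C[C@H](C)N(C)C(C)=O)c1-c1ccc(OC)c2c(OC)cc(C)cc12 | intermediate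
33 | (3S)-5-(4,5-dimethoxy-7-methylnaphthalen-1-yl)-6,8-dimethoxy-1,2,3-trimethyl-3,4-dihydroisoquinolin-2-ium chloride | COc1cc(OC)c2c(c1-c1ccc(OC)c3c(OC)cc(C)cc13)C[C@H](C)[N+](C)=C2C.[Cl-] | intermediate
34 | (1R,3S)-5-(4,5-dimethoxy-7-methylnaphthalen-1-yl)-6,8-dimethoxy-1,2,3-trimethyl-1,2,3,4-tetrahydroisoquinoline | COc1cc(OC)c2c(c1-c1ccc(OC)c3c(OC)cc(C)cc13)C[C@H](C)N(C)[C@@H]2C | target

**Step count**

Total steps: 16. Longest linear sequence: 12 steps (1–4, 8–11, 13–16).

**Steps most likely to fail**

Step 13. Several processes could spoil it: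
- The naphthyl chromophore may take up most of the light and slow the loss of N2.
- Photochemical E to Z isomerisation of the naphthyl alkene would bring the naphthalene within reach of the ketene carbon.
- Ketene that is not trapped quickly may acylate the phenol already formed.

The fallback makes the same vinylketene without light; it sets out from 21 and comes back at 29. Wolff rearrangement of 21 with PhCO2Ag (cat.) and Et3N in aqueous THF in the dark should give (3E)-3-[(2S)-2-[tert-butoxycarbonyl(methyl)amino]propyl]-4-(4,5-dimethoxy-7-methylnaphthalen-1-yl)but-3-enoic acid F1. The neutral reagent 1-chloro-N,N,2-trimethylpropenylamine in CH2Cl2 converts it into (3E)-3-[(2S)-2-[tert-butoxycarbonyl(methyl)amino]propyl]-4-(4,5-dimethoxy-7-methylnaphthalen-1-yl)but-3-enoyl chloride F2 without touching the Boc group. Slow addition of Et3N to F2 and excess 24 in toluene at 80 °C in a closed vessel removes HCl from the doubly activated α-position. This gives 25, which runs through 26, 27 and 28 to 29 purely thermally.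

Step 8. Addition of a branched, stabilised carbanion to an electron-rich, peri-hindered aldehyde may be slow, and the E/Z selectivity may erode on prolonged heating. The fallback activates the aldehyde instead of the nucleophile; it sets out from 13 and 10 and comes back at 17.
- Sodium diethyl malonate (NaH, THF) opens 13 to sodium N-(tert-butoxycarbonyl)-N-[(2S)-5-ethoxy-4-(ethoxycarbonyl)-5-oxopentan-2-yl]sulfamate F3.
- Aqueous citric acid then gives diethyl 2-[(2S)-2-(tert-butoxycarbonylamino)propyl]propanedioate F4.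
- KOH in aqueous EtOH followed by cold acidification gives 2-[(2S)-2-(tert-butoxycarbonylamino)propyl]propanedioic acid F5.
- Heating F5 with 10 in pyridine/piperidine at 90 °C is the Doebner variant of the Knoevenagel condensation. Piperidine turns the aldehyde into a more electrophilic iminium ion, and decarboxylative elimination places the aryl group trans to the carboxyl group. This should give (E)-2-[(2S)-2-(tert-butoxycarbonylamino)propyl]-3-(4,5-dimethoxy-7-methylnaphthalen-1-yl)prop-2-enoic acid F6.
- Coupling of F6 with MeNHOMe·HCl (EDC·HCl, iPr2NEt, CH2Cl2) returns to 17.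

Step 3. The weak Vilsmeier electrophile may convert a ring whose methoxy donor is twisted by the peri acetate only slowly. Forcing the reaction may bring attack on the methyl-bearing ring or loss of the acetate. The fallback separates C–H functionalisation from C–C bond formation; it sets out from 6 and comes back at 10.
- NBS in MeCN at 0 °C (para-selective bromination of methoxyarenes) should give 5-bromo-8-methoxy-3-methylnaphthalen-1-yl acetate F7.
- K2CO3 in MeOH frees 5-bromo-8-methoxy-3-methylnaphthalen-1-ol F8.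
- MeI in DMF methylates it to 1-bromo-4,5-dimethoxy-7-methylnaphthalene F9.
- Bromine–lithium exchange with n-BuLi in THF at −78 °C gives (4,5-dimethoxy-7-methylnaphthalen-1-yl)lithium F10.
- Quenching F10 with DMF and aqueous work-up delivers 10.

**Further compounds**

F1 | step 13 | (3E)-3-[(2S)-2-[tert-butoxycarbonyl(methyl)amino]propyl]-4-(4,5-dimethoxy-7-methylnaphthalen-1-yl)but-3-enoic acid | OC(=O)C/C(C[C@H](C)N(C)C(=O)OC(C)(C)C)=C/c1ccc(OC)c2c(OC)cc(C)cc12
F2 | step 13 | (3E)-3-[(2S)-2-[tert-butoxycarbonyl(methyl)amino]propyl]-4-(4,5-dimethoxy-7-methylnaphthalen-1-yl)but-3-enoyl chloride | ClC(=O)C/C(C[C@H](C)N(C)C(=O)OC(C)(C)C)=C/c1ccc(OC)c2c(OC)cc(C)cc12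
F3 | step 8 | sodium N-(tert-butoxycarbonyl)-N-[(2S)-5-ethoxy-4-(ethoxycarbonyl)-5-oxopentan-2-yl]sulfamate | CCOC(=O)C(C[C@H](C)N(C(=O)OC(C)(C)C)S(=O)(=O)[O-])C(=O)OCC.[Na+]
F4 | step 8 | diethyl 2-[(2S)-2-(tert-butoxycarbonylamino)propyl]propanedioate | CCOC(=O)C(C[C@H](C)NC(=O)OC(C)(C)C)C(=O)OCC
F5 | step 8 | 2-[(2S)-2-(tert-butoxycarbonylamino)propyl]propanedioic acid | OC(=O)C(C[C@H](C)NC(=O)OC(C)(C)C)C(O)=O
F6 | step 8 | (E)-2-[(2S)-2-(tert-butoxycarbonylamino)propyl]-3-(4,5-dimethoxy-7-methylnaphthalen-1-yl)prop-2-enoic acid | OC(=O)/C(C[C@H](C)NC(=O)OC(C)(C)C)=C/c1ccc(OC)c2c(OC)cc(C)cc12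
F7 | step 3 | 5-bromo-8-methoxy-3-methylnaphthalen-1-yl acetate | COc1ccc(Br)c2cc(C)cc(OC(C)=O)c12
F8 | step 3 | 5-bromo-8-methoxy-3-methylnaphthalen-1-ol | COc1ccc(Br)c2cc(C)cc(O)c12
F9 | step 3 | 1-bromo-4,5-dimethoxy-7-methylnaphthalene | COc1ccc(Br)c2cc(C)cc(OC)c12
F10 | step 3 | (4,5-dimethoxy-7-methylnaphthalen-1-yl)lithium | COc1ccc([Li])c2cc(C)cc(OC)c12
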